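(The numbers are those of an exercise; no experiment stands behind them.)

Time is the budget here: in 4.0 min a free monomer meets the living ends a countable number of times, and that count tells me how much free monomer is left.

all flasks: initiator 5 mol%

| run | free monomer | remark | time |
|---|---|---|---|
| summer | 0.0050 M | one stirred flow tank at steady state, fed with the mixture as stated, mean residence time 4.0 min |  |
| winter | 0.0050 M (fed, over 3.20 min) | a stirred flask in which free monomer is dosed at a steady rate over 3.20 min without added volume, worked up at 4.0 min | 4.0 min |
| autumn | 0.0050 M | a closed flask charged with all of it at once and left for 4.0 min | 4.0 min |

    free monomer + initiator → living end + monomer in chains (k1 = 150 /M/s)
    free monomer + living end → monomer in chains + living end, rate k2*[living end]*[free monomer] (k2 = 74 /M/s)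
    initiator + monomer in chains → initiator + over-reaction product (k3 = 190 /M/s)

- the set-up with the highest amount of monomer in chains at the outlet or at the end, in percent of the free monomer put in ("none" if the first two lie within 2 percentage points) (summer / winter / autumn / none)
- amount of monomer in chains at the outlet or at the end, in percent of the free monomer put in, summer
- amount of monomer in chains at the outlet or at the end, in percent of the free monomer put in, winter
- amount of monomer in chains at the outlet or at the end, in percent of the free monomer put in, autumn

- the stated concentrations are those of everything mixed, before any reaction; amounts are the same in each set-up
- the feed brings no volume worth counting
- run time (winter): 4.0 min

I hold autumn against its neighbour winter, which has the same charge and the same work-up time and differs in when the free monomer arrives. With living ends at the full initiator charge of 2.50 × 10⁻⁴ M, free monomer falls pseudo-first-order. Autumn's count is then 4.44: this is the turnover count, the growth constant times the living ends times the time of exposure. The fraction of free monomer left is e to the minus the count, 1.18% in autumn. That start is fair for autumn because initiator there has a half-life of 0.924 s at full free monomer, shorter than the 37.5 s in which growth at full living ends halves free monomer. Step 3 needs initiator, and in autumn that half-life of initiator is also shorter than the 0.24 min in which step 3 at charged initiator halves the monomer in chains, so I expect over-reaction to take little from the 98.8% of free monomer reckoned as used in autumn.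

Taking living ends at full charge in winter as well, I reckon a count of 3.55 spent while dosing, which brings free monomer to the charge divided by that count, times one minus e to its minus value: 0.00137 M. After dosing ends, winter has a count of 0.888 left, smaller than autumn's, so I reckon 11.3% of the charge stays free and 88.7% is used in winter. The gap in free monomer, 10 percentage points, is wider than the margin of 2 points, so between these two I commit to autumn.

The forecast, which holds that “slow dosing keeps monomer low”, names autumn and gives 61.1% for summer, 86.9% for winter and 98.6% for autumn.

The simulation gives autumn as best, with 61.1% for summer, 86.9% for winter and 98.6% for autumn. Winter ends with 11.2% of its charge as free monomer. In the summer tank, free monomer stays on average for the residence time, so the same count enters differently: the fraction left is one over one plus the count, 18.4%. The summer tank holds 17.9% of the charge as free monomer.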